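Ring A of the flavanone is a benzene ring fused at C4a–C8a that carries oxygen only at C7 and hydrogen at C5, C6 and C8. Its four carbons C5–C8 and the C7 oxygen therefore map onto 1-methoxy-3-silyloxybutadiene, and the C4a–C8a edge onto the C5=C6 bond of a 2-aryl-2,3-dihydropyran-4-one. Everything rests on this late benzannulation: one operation forms C4a–C5 and C8–C8a by [4+2] cycloaddition and aromatises by loss of methanol and benzenesulfenic acid. The precursor is the (2S)-dihydropyranone carrying the protected (3R,4S)-chromandiol at C2 and a phenylsulfinyl activator and leaving group at C5.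

Key step: step 10

Abbreviations: TBS = tert-butyldimethylsilyl; Ar = (3R,4S)-8-(benzyloxy)-3,4-bis[(tert-butyldimethylsilyl)oxy]-2,2-dimethylchroman-6-yl.

Assumption: the (S)-BINOL/Ti(OiPr)4 catalyst is taken to direct the diene to the Si face of the aryl aldehyde, the sense it shows with allyl and silyl enol ether nucleophiles. The (R)-ligand is equally available if a first run shows the opposite sense.

Step 1
Reactants: 1 3,4-dihydroxybenzaldehyde
Product: 2 3-(benzyloxy)-4-hydroxybenzaldehyde
Conditions: NaH (2.1 equiv), DMF, 0 °C to rt; BnBr (1.0 equiv); aq. HCl work-up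
Reagents that add atoms: benzyl bromide, BrCc1ccccc1
Why: Regioselective Williamson etherification: after double deprotonation the 4-oxygen is delocalised into the para formyl group, so the 3-oxygen is the stronger nucleophile and takes up the single equivalent of benzyl bromide.

Step 2
Reactants: 2 3-(benzyloxy)-4-hydroxybenzaldehyde, 3 3-chloro-3-methylbut-1-yne
Product: 4 3-(benzyloxy)-4-[(2-methylbut-3-yn-2-yl)oxy]benzaldehyde
Conditions: DBU (1.3 equiv), CuCl2·2H2O (1 mol %), MeCN, 0 °C
Reagents that add atoms: none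
Why: Copper-catalysed propargylic O-alkylation of a phenol with a tertiary propargylic chloride runs through a copper acetylide/allenylidene species and is most efficient with acidic, vanillin-type phenols such as 2, whose only free hydroxyl is the one para to the formyl group (the future chroman O1).

Step 3
Reactants: 4 3-(benzyloxy)-4-[(2-methylbut-3-yn-2-yl)oxy]benzaldehyde
Product: 6 8-(benzyloxy)-2,2-dimethyl-2H-chromene-6-carbaldehyde, via allenyl phenol 5 (not isolated)
Conditions: PhNEt2, 190 °C
Reagents that add atoms: none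
Why: Aromatic propargyl Claisen rearrangement: the [3,3]-shift can only reach the one free ortho carbon because the other bears the benzyloxy group, and 5 then undergoes a 1,5-hydrogen shift and oxa-6π electrocyclisation to close the 2,2-dimethyl-2H-pyran ring.

Step 4
Reactants: 6 8-(benzyloxy)-2,2-dimethyl-2H-chromene-6-carbaldehyde
Product: 7 (3R,4R)-8-(benzyloxy)-3,4-epoxy-2,2-dimethylchromane-6-carbaldehyde
Conditions: (R,R)-N,N'-bis(3,5-di-tert-butylsalicylidene)-1,2-cyclohexanediaminomanganese chloride [(R,R)-(salen)MnCl, 4 mol %], 4-phenylpyridine N-oxide (20 mol %), aq. NaOCl (pH 11.3), CH2Cl2, 0 °C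
Reagents that add atoms: sodium hypochlorite, [Na+].[O-]Cl
Why: Jacobsen–Katsuki epoxidation, for which 2,2-dimethylchromenes are the benchmark cis-alkene class: the (R,R)-catalyst transfers oxygen to the face that gives the (3R,4R)-epoxide and so fixes C3 in its final configuration, while cold buffered biphasic bleach should leave the aryl aldehyde and the benzyl ether alone.

Step 5
Reactants: 7 (3R,4R)-8-(benzyloxy)-3,4-epoxy-2,2-dimethylchromane-6-carbaldehyde
Product: 8 (3R,4S)-8-(benzyloxy)-3,4-dihydroxy-2,2-dimethylchromane-6-carbaldehyde (trans-diol)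
Conditions: acetone/1 M aq. H2SO4 (2:1), 0 °C to rt
Reagents that add atoms: water, O
Why: Acid-catalysed epoxide hydrolysis with anti opening: water attacks benzylic C4 with inversion while the C3–O bond is untouched, so the (3R,4R)-epoxide gives the trans (3R,4S)-diol, and the 6-formyl group para to O1 damps cation character at C4 and with it leakage to the cis-diol.

Step 6
Reactants: 8 (3R,4S)-8-(benzyloxy)-3,4-dihydroxy-2,2-dimethylchromane-6-carbaldehyde
Product: 9 (3R,4S)-8-(benzyloxy)-3,4-bis[(tert-butyldimethylsilyl)oxy]-2,2-dimethylchromane-6-carbaldehyde (Ar–CHO)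
Conditions: TBSOTf (3 equiv), 2,6-lutidine (4 equiv), CH2Cl2, 0 °C to rt
Reagents that add atoms: tert-butyldimethylsilyl triflate, CC(C)(C)[Si](C)(C)OS(=O)(=O)C(F)(F)F
Why: Silylation with a silyl triflate and a hindered pyridine base covers both secondary alcohols, including the neopentyl-type C3–OH, without touching the stereocentres or the non-enolisable aldehyde, and the ethers withstand Lewis acids, peracid and dilute acid yet leave with fluoride.

Step 7
Reactants: 9 Ar–CHO, 10 (E)-1-methoxy-3-(trimethylsilyloxy)buta-1,3-diene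
Product: 12 (2S)-2-Ar-2,3-dihydro-4H-pyran-4-one, via silyl aldol adduct 11 (not isolated)
Conditions: (S)-BINOL (20 mol %), Ti(OiPr)4 (10 mol %), 4 Å MS, Et2O, −20 °C; then TFA, CH2Cl2, 0 °C, brief
Reagents that add atoms: none
Why: Titanium–BINOL-catalysed asymmetric hetero-Diels–Alder reaction running through a Mukaiyama aldol addition and acid-induced cyclisation with loss of methanol: the chiral Lewis acid exposes the Si face of the aldehyde and sets C2 as S under catalyst control, since the chroman stereocentres are too remote to interfere, and any minor isomer is a diastereomer that can be removed by chromatography or crystallisation.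

Step 8
Reactants: 12 (2S)-2-Ar-2,3-dihydro-4H-pyran-4-one, 13 thiophenol
Product: 16 (2S)-2-Ar-5-(phenylsulfanyl)-2,3-dihydro-4H-pyran-4-one, via benzenesulfenyl chloride 14 (not isolated), via chloro sulfide adduct 15 (not isolated)
Conditions: 13, NCS, CH2Cl2, 0 °C; add 12, −78 °C to 0 °C; then Et3N, 0 °C
Reagents that add atoms: N-chlorosuccinimide, O=C1CCC(=O)N1Cl (its chlorine is present only in 14 and 15)
Why: Electrophilic sulfenylation of a vinylogous ester by addition–elimination: C5 is the nucleophilic carbon of the enol ether, so 14 adds there with chloride capture at C6, and triethylamine removes HCl from 15 through the acidic C5–H to restore the conjugated C5=C6 bond.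

Step 9
Reactants: 16 (2S)-2-Ar-5-(phenylsulfanyl)-2,3-dihydro-4H-pyran-4-one
Product: 17 (2S)-2-[(3R,4S)-8-(benzyloxy)-3,4-bis[(tert-butyldimethylsilyl)oxy]-2,2-dimethylchroman-6-yl]-5-(phenylsulfinyl)-2,3-dihydro-4H-pyran-4-one (both epimers at sulfur)
Conditions: mCPBA (1.0 equiv), CH2Cl2, −40 °C to 0 °C
Reagents that add atoms: mCPBA, O=C(OO)c1cccc(Cl)c1
Why: Chemoselective sulfide-to-sulfoxide oxidation with one equivalent of peracid at low temperature, where sulfur reacts far faster than the electron-poor C5=C6 bond or the sulfoxide formed, and both sulfur epimers are carried on because sulfur is expelled in step 10.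

Step 10
Reactants: 17 (2S)-2-Ar-5-(phenylsulfinyl)-2,3-dihydro-4H-pyran-4-one, 10 (E)-1-methoxy-3-(trimethylsilyloxy)buta-1,3-diene
Product: 21 (2S)-2-[(3R,4S)-8-(benzyloxy)-3,4-bis[(tert-butyldimethylsilyl)oxy]-2,2-dimethylchroman-6-yl]-7-hydroxychroman-4-one, via cycloadduct 18 (not isolated), via sulfinyl enone 19 (not isolated), via dienone 20 (not isolated)
Conditions: 10 (4 equiv), ZnBr2 (1.2 equiv), CH2Cl2, −20 °C to 0 °C; then 0.1 M aq. HCl, THF, 0 °C; then PhMe, 70 °C
Reagents that add atoms: none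
Why: ZnBr2 chelated between the sulfinyl oxygen and the C4 carbonyl oxygen lowers the LUMO of the push–pull C5=C6 bond, and the diene adds in an asynchronous normal-demand Diels–Alder reaction whose leading bond joins its CH2 terminus to C6 (future C8a) and whose second bond joins the methoxy-bearing carbon to C5 (future C4a), giving cis-fused 18, and a stepwise Michael/ring-closure variant would end at the same ring. The closest known reaction type is the cycloaddition of 1-alkoxy-3-silyloxydienes to sulfinyl-activated enones, sulfinylquinones and 3-sulfinylchromones, where the sulfoxide makes the alkene an alkyne equivalent and phenols result. Ring A is closed by intermolecular [4+2] cycloaddition, both ring bonds being made in that event, and is then aromatised: dilute acid at 0 °C converts 18 into enone 19 with loss of methanol, warming triggers sulfoxide syn-elimination with the C8a–H that suprafacial addition has placed cis to sulfur, and the resulting 20 enolises to phenol 21. No lasting stereocentre is created, because C4a, C5 and C8a all become sp2, so endo/exo selectivity, facial selectivity and the configuration at sulfur are irrelevant, and C2 is a spectator under these base-free conditions. The step needs regioselectivity in the cycloaddition (oxygen at C7, not C6), which is secured by the two acceptors on C5 that make C6 the only electrophilic terminus, matched to the largest HOMO coefficient at the diene CH2. It also needs regioselectivity in the elimination (towards C8a, not C5), which is secured by keeping the zinc-bound sulfoxide cold until C5 has become vinylic, and no thiophile is added, so that the reversible [2,3]-shift of allylic sulfoxide 19 stays unproductive.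

Step 11
Reactants: 21 (2S)-2-Ar-7-hydroxychroman-4-one
Product: 22 (2S)-2-[(3R,4S)-3,4-bis[(tert-butyldimethylsilyl)oxy]-8-hydroxy-2,2-dimethylchroman-6-yl]-7-hydroxychroman-4-one
Conditions: H2 (1 atm), 10% Pd/C, EtOAc, rt
Reagents that add atoms: none
Why: Catalytic hydrogenolysis of an aryl benzyl ether under neutral conditions on chromatographed, sulfur-free 21; it is run while C4–O is still a bulky silyl ether, so that the benzylic C4–O and C2–O1 bonds and the deactivated aryl ketone should not be reduced.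

Step 12
Reactants: 22 (2S)-2-[(3R,4S)-3,4-bis[(tert-butyldimethylsilyl)oxy]-8-hydroxy-2,2-dimethylchroman-6-yl]-7-hydroxychroman-4-one
Product: 23 (2S)-7-hydroxy-2-[(3R,4S)-3,4,8-trihydroxy-2,2-dimethylchroman-6-yl]chroman-4-one (CNP0281318.3)
Conditions: HF·pyridine, extra pyridine, THF, 0 °C to rt; pH 7 buffer
Reagents that add atoms: none
Why: Fluoride-driven Si–O cleavage in a buffered, weakly acidic medium, which is known to remove neopentyl-type secondary silyl ethers; basic fluoride is avoided because retro-oxa-Michael opening of ring C to the chalcone would racemise C2, and strong acid is avoided because the C4 benzylic alcohol can ionise.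

Compound list
1 | 3,4-dihydroxybenzaldehyde | O=Cc1ccc(O)c(O)c1 | starting material
2 | 3-(benzyloxy)-4-hydroxybenzaldehyde | O=Cc1ccc(O)c(OCc2ccccc2)c1 | intermediate
3 | 3-chloro-3-methylbut-1-yne | CC(C)(Cl)C#C | starting material
4 | 3-(benzyloxy)-4-[(2-methylbut-3-yn-2-yl)oxy]benzaldehyde | O=Cc1ccc(OC(C)(C)C#C)c(OCc2ccccc2)c1 | intermediate
5 | 3-(benzyloxy)-4-hydroxy-5-(3-methylbuta-1,2-dien-1-yl)benzaldehyde | O=Cc1cc(C=C=C(C)C)c(O)c(OCc2ccccc2)c1 | intermediate
6 | 8-(benzyloxy)-2,2-dimethyl-2H-chromene-6-carbaldehyde | CC1(C)C=Cc2cc(C=O)cc(OCc3ccccc3)c2O1 | intermediate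
7 | (3R,4R)-8-(benzyloxy)-3,4-epoxy-2,2-dimethylchromane-6-carbaldehyde | CC1(C)Oc2c(OCc3ccccc3)cc(C=O)cc2[C@H]4O[C@@H]14 | intermediate
8 | (3R,4S)-8-(benzyloxy)-3,4-dihydroxy-2,2-dimethylchromane-6-carbaldehyde | CC1(C)Oc2c(OCc3ccccc3)cc(C=O)cc2[C@H](O)[C@H]1O | intermediate
9 | (3R,4S)-8-(benzyloxy)-3,4-bis[(tert-butyldimethylsilyl)oxy]-2,2-dimethylchromane-6-carbaldehyde | CC1(C)Oc2c(OCc3ccccc3)cc(C=O)cc2[C@H](O[Si](C)(C)C(C)(C)C)[C@H]1O[Si](C)(C)C(C)(C)C | intermediate
10 | (E)-1-methoxy-3-(trimethylsilyloxy)buta-1,3-diene | CO/C=C/C(=C)O[Si](C)(C)C | starting material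
11 | (1E,5S)-5-Ar-1-methoxy-5-[(trimethylsilyl)oxy]pent-1-en-3-one | CC1(C)Oc2c(OCc3ccccc3)cc([C@H](CC(=O)/C=C/OC)O[Si](C)(C)C)cc2[C@H](O[Si](C)(C)C(C)(C)C)[C@H]1O[Si](C)(C)C(C)(C)C | intermediate
12 | (2S)-2-Ar-2,3-dihydro-4H-pyran-4-one | CC1(C)Oc2c(OCc3ccccc3)cc([C@@H]3CC(=O)C=CO3)cc2[C@H](O[Si](C)(C)C(C)(C)C)[C@H]1O[Si](C)(C)C(C)(C)C | intermediate
13 | thiophenol | Sc1ccccc1 | starting material
14 | benzenesulfenyl chloride | ClSc1ccccc1 | intermediate
15 | (2S)-2-Ar-6-chloro-5-(phenylsulfanyl)tetrahydro-4H-pyran-4-one (mixture at C5 and C6) | CC1(C)Oc2c(OCc3ccccc3)cc([C@@H]3CC(=O)C(Sc4ccccc4)C(Cl)O3)cc2[C@H](O[Si](C)(C)C(C)(C)C)[C@H]1O[Si](C)(C)C(C)(C)C | intermediate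
16 | (2S)-2-Ar-5-(phenylsulfanyl)-2,3-dihydro-4H-pyran-4-one | CC1(C)Oc2c(OCc3ccccc3)cc([C@@H]3CC(=O)C(Sc4ccccc4)=CO3)cc2[C@H](O[Si](C)(C)C(C)(C)C)[C@H]1O[Si](C)(C)C(C)(C)C | intermediate
17 | (2S)-2-[(3R,4S)-8-(benzyloxy)-3,4-bis[(tert-butyldimethylsilyl)oxy]-2,2-dimethylchroman-6-yl]-5-(phenylsulfinyl)-2,3-dihydro-4H-pyran-4-one (both epimers at sulfur) | CC1(C)Oc2c(OCc3ccccc3)cc([C@@H]3CC(=O)C(S(=O)c4ccccc4)=CO3)cc2[C@H](O[Si](C)(C)C(C)(C)C)[C@H]1O[Si](C)(C)C(C)(C)C | intermediate
18 | (2S)-2-Ar-5-methoxy-4a-(phenylsulfinyl)-7-[(trimethylsilyl)oxy]-2,3,4a,5,8,8a-hexahydro-4H-chromen-4-one (cis-fused; mixture at C5 and sulfur) | CC1(C)Oc2c(OCc3ccccc3)cc([C@@H]3CC(=O)C4(S(=O)c5ccccc5)C(OC)C=C(O[Si](C)(C)C)CC4O3)cc2[C@H](O[Si](C)(C)C(C)(C)C)[C@H]1O[Si](C)(C)C(C)(C)C | intermediate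
19 | (2S)-2-Ar-4a-(phenylsulfinyl)-2,3,8,8a-tetrahydro-4H-chromene-4,7(4aH)-dione (cis-fused) | CC1(C)Oc2c(OCc3ccccc3)cc([C@@H]3CC(=O)C4(S(=O)c5ccccc5)C=CC(=O)CC4O3)cc2[C@H](O[Si](C)(C)C(C)(C)C)[C@H]1O[Si](C)(C)C(C)(C)C | intermediate
20 | (2S)-2-Ar-2,3-dihydro-4H-chromene-4,7(8H)-dione | CC1(C)Oc2c(OCc3ccccc3)cc([C@@H]3CC(=O)C4=C(CC(=O)C=C4)O3)cc2[C@H](O[Si](C)(C)C(C)(C)C)[C@H]1O[Si](C)(C)C(C)(C)C | intermediate
21 | (2S)-2-[(3R,4S)-8-(benzyloxy)-3,4-bis[(tert-butyldimethylsilyl)oxy]-2,2-dimethylchroman-6-yl]-7-hydroxychroman-4-one | CC1(C)Oc2c(OCc3ccccc3)cc([C@@H]3CC(=O)c4ccc(O)cc4O3)cc2[C@H](O[Si](C)(C)C(C)(C)C)[C@H]1O[Si](C)(C)C(C)(C)C | intermediate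
22 | (2S)-2-[(3R,4S)-3,4-bis[(tert-butyldimethylsilyl)oxy]-8-hydroxy-2,2-dimethylchroman-6-yl]-7-hydroxychroman-4-one | CC1(C)Oc2c(O)cc([C@@H]3CC(=O)c4ccc(O)cc4O3)cc2[C@H](O[Si](C)(C)C(C)(C)C)[C@H]1O[Si](C)(C)C(C)(C)C | intermediate
23 | (2S)-7-hydroxy-2-[(3R,4S)-3,4,8-trihydroxy-2,2-dimethylchroman-6-yl]chroman-4-one | CC1(C)Oc2c(O)cc([C@@H]3CC(=O)c4ccc(O)cc4O3)cc2[C@H](O)[C@H]1O | target

Total step count: 12
Longest linear sequence: 12 steps (1 to 23)

Steps most likely to fail

Step 10.
- What may go wrong: the cycloaddition may be too slow on an alkene that still carries the O1 donor, so that the Lewis acid consumes the diene first. Sulfenic acid may be lost towards C5 before methanol has left. Zinc may ionise the para-alkoxybenzylic C2–O1 bond and erode C2, or O1 may be β-eliminated from 19 with opening of ring C.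
- Fallback (sets out from 9, returns at 22): ring A is bought instead of built. Claisen–Schmidt condensation of 9 with commercial 1-[4-(benzyloxy)-2-hydroxyphenyl]ethanone (KOH, EtOH, rt) should give (E)-1-[4-(benzyloxy)-2-hydroxyphenyl]-3-Ar-prop-2-en-1-one F1. NaOAc in refluxing EtOH closes ring C by intramolecular oxa-Michael addition to (2S)-2-Ar-7-(benzyloxy)chroman-4-one F2 together with (2R)-2-Ar-7-(benzyloxy)chroman-4-one F3. These two are diastereomers because Ar is a single enantiomer, so they are separated by preparative HPLC, and F3 is returned to the same equilibration through F1. Hydrogenolysis of both benzyl ethers of F2 (H2, Pd/C, EtOAc) gives 22.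

Step 7.
- What may go wrong: addition to a hindered, electron-rich aldehyde may be sluggish, facial selectivity at the carbonyl group may be poor, or the sense of induction may be the wrong one.
- Fallback (sets out from 9, returns at 12): catalyst control is given up in favour of separation. ZnCl2 in THF at rt promotes the achiral cyclocondensation of 9 with 10 to 2-Ar-6-methoxy-4-[(trimethylsilyl)oxy]-3,6-dihydro-2H-pyran F4 (isomer mixture). TFA converts this into 12 and (2R)-2-Ar-2,3-dihydro-4H-pyran-4-one F5. The two diastereomers are parted by preparative HPLC on a chiral phase or by crystallisation.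

Step 8.
- What may go wrong: the sulfenyl chloride may attack or chlorinate the electron-rich chroman arene, or it may add incompletely to the carbonyl-deactivated enol ether.
- Fallback (sets out from 12, returns at 16): the C5–S bond is made by cross-coupling instead of electrophilic sulfenylation. α-Iodination with I2 and pyridine in CH2Cl2 should give (2S)-2-Ar-5-iodo-2,3-dihydro-4H-pyran-4-one F6. Pd2(dba)3/Xantphos with iPr2NEt in dioxane then couples F6 with 13 to give 16.

Further compounds
F1 | step 10 | (E)-1-[4-(benzyloxy)-2-hydroxyphenyl]-3-Ar-prop-2-en-1-one | CC1(C)Oc2c(OCc3ccccc3)cc(/C=C/C(=O)c3ccc(OCc4ccccc4)cc3O)cc2[C@H](O[Si](C)(C)C(C)(C)C)[C@H]1O[Si](C)(C)C(C)(C)C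
F2 | step 10 | (2S)-2-Ar-7-(benzyloxy)chroman-4-one | CC1(C)Oc2c(OCc3ccccc3)cc([C@@H]3CC(=O)c4ccc(OCc5ccccc5)cc4O3)cc2[C@H](O[Si](C)(C)C(C)(C)C)[C@H]1O[Si](C)(C)C(C)(C)C
F3 | step 10 | (2R)-2-Ar-7-(benzyloxy)chroman-4-one | CC1(C)Oc2c(OCc3ccccc3)cc([C@H]3CC(=O)c4ccc(OCc5ccccc5)cc4O3)cc2[C@H](O[Si](C)(C)C(C)(C)C)[C@H]1O[Si](C)(C)C(C)(C)C
F4 | step 7 | 2-Ar-6-methoxy-4-[(trimethylsilyl)oxy]-3,6-dihydro-2H-pyran (mixture at C2 and C6) | CC1(C)Oc2c(OCc3ccccc3)cc(C3CC(O[Si](C)(C)C)=CC(OC)O3)cc2[C@H](O[Si](C)(C)C(C)(C)C)[C@H]1O[Si](C)(C)C(C)(C)C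
F5 | step 7 | (2R)-2-Ar-2,3-dihydro-4H-pyran-4-one | CC1(C)Oc2c(OCc3ccccc3)cc([C@H]3CC(=O)C=CO3)cc2[C@H](O[Si](C)(C)C(C)(C)C)[C@H]1O[Si](C)(C)C(C)(C)C
F6 | step 8 | (2S)-2-Ar-5-iodo-2,3-dihydro-4H-pyran-4-one | CC1(C)Oc2c(OCc3ccccc3)cc([C@@H]3CC(=O)C(I)=CO3)cc2[C@H](O[Si](C)(C)C(C)(C)C)[C@H]1O[Si](C)(C)C(C)(C)C
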